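## Structural features

The target is a flavone: a benzene ring (ring A) is fused through C4a and C8a to a 4-pyranone (ring C), and C2 of the pyranone carries a 4-hydroxyphenyl group (ring B) through a single C–C bond. There is no stereocenter, so the whole problem is one of substitution pattern. Ring A bears no hydrogen: C5, C6 and C8 carry methoxy groups, C7 a free hydroxyl, C8a the ring oxygen and C4a the carbonyl carbon C4; C3 of ring C carries a fourth methoxy group. Two phenols (C7 and C4') must end free beside four methyl ethers, so the C7 oxygen must be told apart from its two methoxy neighbours, and the C8a oxygen from the C5 oxygen. The fragile points are the C5 methoxy group, which lies peri to the carbonyl and is lost to Lewis acids once the chromone exists, and the free polyoxygenated ring A, which is easily oxidised to quinones. The end of the route must therefore avoid Lewis acids and oxidants. The real difficulty is the regiodefined hexasubstitution of ring A and the placing of the C3 oxygen. The key step uses the fact that C4 is bonded to C4a, which lies between the oxygen-bearing carbons C5 and C8a: a nitrile oxide on that carbon is shielded on both sides against dimerisation and can deliver C4 to a two-carbon partner that brings C3, C2 and ring B.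

## Logic of the disconnections

**20 back to 17.** The O1–C2 bond of ring C is cut and the C4 carbonyl is traced to a nitrogen-bearing carbon, which leads through 19 and 18 to 17. In 17 an N–O bond holds C4 and C2 at the correct oxidation level and three benzyl ethers mask the C7, C8a and C4' oxygens. The cut is made here so that the free phenols and the chromone with its sensitive C5 methoxy group appear only in the last operation. One reduction then removes four masks at once. The forward step must cleave N–O and three O–benzyl bonds without reducing the vinylogous amide, and the ring closure may use a Brønsted acid only.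

**17 back to 15.** The C3–O bond is cut, through the C3–I bond of 16. The position is the only C–H of the heteroaromatic core and ring A has none, so substitution can be directed there. This takes the C3 oxygen out of the cycloaddition partners, so that a plain terminal alkyne suffices. The forward iodination must prefer that carbon to the positions ortho to the benzyloxy group of ring B, and the C–O coupling must outrun reductive loss of iodine.

**15 back to 13 and 14.** The C3–C4 bond and the bond from the dipole oxygen to C2 are cut. The molecule falls into a ring A piece that carries C4 and a ring B piece that carries C2 and C3, and 14 is bought. The forward step needs a dipole that does not dimerise and complete 3,5-regiochemistry.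

**13 back to 10.** No skeletal bond is cut. The C≡N–O unit is traced through 12 and 11 to the formyl group of 10. An aldehyde is the simplest one-carbon handle on a fully substituted ring. The forward chlorination must attack the oxime carbon only, which is helped by the absence of any ring C–H.

**10 back to 8.** Two O–benzyl bonds are cut to give 9, and 9 is traced to 8 by restoring one O–methyl bond and one O–isopropyl bond. 8 has a mirror plane through the formyl carbon and the C7 oxygen, so cleavage of either ortho methoxy group gives the same compound and no regiochemical choice arises. The forward Lewis acid step must stop after one chelation-controlled demethylation, remove the secondary alkyl group and leave the other three methyl ethers.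

**8 back to 5.** The C4a–C4 bond is cut. The only ring hydrogen of 5 lies between two methoxy groups, the best case for directed lithiation. The oxygen protecting group of 5 must therefore be inert to alkyllithium, which is why it is isopropyl and not benzyl.

**5 back to 1.** The O–isopropyl bond is cut to give 4, and then the ring C–O bond at the future C7 is cut to give 1. 1 is bought and symmetric: its two ring hydrogens are equivalent and each lies between two methoxy groups. The forward step needs monolithiation and an oxidation of the C–B bond that does not go on to oxidise the electron-rich phenol.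

## Other disconnections considered

**Alternative 1:** Ring A is cut out as a whole. C4a and C8a come from a pyranone and C5 to C8 from a squaric ester. The last bond formed is C8–C8a.
- Forward: halogen–metal exchange of 2-[4-(benzyloxy)phenyl]-5-bromo-3-methoxy-4H-pyran-4-one A4 and addition to 3-tert-butoxy-4-methoxycyclobut-3-ene-1,2-dione A3 would give the 4-hydroxycyclobutenone A2. Heating A2 would open the four-membered ring to a dienylketene, whose ketene carbon closes on pyranone C6 in a six-electron electrocyclisation; tautomerisation then gives the 5,8-hydroquinone A1.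
- In favour: all five ring A oxygens are placed by construction, the C7 oxygen is set apart as a tert-butyl ether from the start, and the C3 methoxy group is present before ring A exists. After A1 only methylation of the C5 and C8 hydroxyls and removal of tert-butyl and benzyl would remain.
- Against: a metalated 4-pyranone is an unusual nucleophile that can add to itself or open. A4 needs a synthesis of its own. The addition to A3 must choose between two very similar carbonyls. The tert-butyl ether can lose isobutene at thermolysis temperature. A1 is a hydroquinone that oxidises readily to the quinone.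
- Comparison: on structure this plan is the better one for the ring A oxygens, because it needs no desymmetrising dealkylation, and for the C3 oxygen, because it needs no late C–H oxygenation. On mechanism the pericyclic cascade is sound in principle, but a pyranonyl group in place of the usual aryl or alkenyl group has thin precedent, whereas the dipole class of the chosen plan is well understood. On step economy the two are about equal, and the alternative is more convergent.

**Alternative 2:** O1–C8a, C4a–C4 and O1–C2 are cut, leaving an aryne and an arylpropiolic acid.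
- Forward: fluoride (CsF) would release the aryne from silyl triflate A6. The carboxylate oxygen of 3-[4-(benzyloxy)phenyl]propiolic acid A7 adds to the aryne carbon remote from the flanking methoxy group (C8a), the aryl anion at C4a takes the acyl carbon, and the resulting phenoxide closes on the ynone to give A5.
- In favour: three bonds and ring C form in one mild operation. The regiochemistry is fixed by the methoxy group next to the aryne, which places the anion at C4a.
- Against: A5 lacks both the C8 and the C3 oxygen. Two later C–H oxygenations would be needed on a flavone whose ring B is also open to electrophiles, and A6 is a tetrasubstituted silyl triflate that needs several steps.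
- Comparison: on bond-forming power the key step is the better one (three bonds against two), and its regiocontrol is the equal of the cycloaddition. On structure it is weaker: the chosen plan has ring A complete before the key step and adds one oxygen afterwards, while this plan must add two. On step economy the short core assembly is offset by those later oxygenations and by the synthesis of A6, so the total would be longer.

**Alternative 3:** Ring B is cut at C1'–C2' and C5'–C6'.
- Forward: the 2-ethynylchromone A9 and 1-methoxy-3-(trimethylsilyloxy)buta-1,3-diene A10 would undergo a (4+2) cycloaddition, the nucleophilic diene terminus bonding to the terminal alkyne carbon. Loss of methanol and desilylation would aromatise the adduct to A8, with the C4' hydroxyl free.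
- In favour: the para hydroxyl is placed by the polarity of the diene and is delivered unprotected. The C3 methoxy group is carried from the start. Ring B is never exposed to electrophilic or metal-mediated steps; on these two points this plan is better than the chosen one, whose step 9 has to discriminate against ring B.
- Against: the cycloaddition builds the simplest part of the molecule, a ring that can be bought, and leaves the hexasubstituted ring A and the 3-methoxychromone to be made by other means inside A9. A9 is also an extended Michael acceptor and a sensitive intermediate.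
- Comparison: on mechanism the Diels–Alder aromatisation is as dependable as the dipolar cycloaddition. On structure it does not touch the real difficulty. On step economy it is clearly worse, because the whole ring A sequence is still needed to reach A9.

Key step: step 8

Remarks on the chemistry (assumptions):
- 1 and 14 are taken as purchasable.
- The structures of 13, 14 and 15 were checked atom by atom against the target numbering and need no correction.
- The symmetric ring A building block is made from 1. A start from 2,6-dimethoxyphenol would first need two more ring oxygens (dibromination and double methoxylation).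
- The C7 oxygen is carried as an isopropyl ether up to the Lewis acid step. A benzyl ether there would meet alkyllithium in step 3 and a dealkylating Lewis acid in step 4. Both benzyl groups are introduced together in step 5.

## Route

Step 1
Reactants: 1 1,2,4,5-tetramethoxybenzene
Product: 4 2,3,5,6-tetramethoxyphenol, via aryllithium 2 (not isolated), via lithium aryltrimethoxyborate 3 (not isolated)
Conditions: n-BuLi (1.05 equiv), TMEDA, THF, 0 °C; B(OMe)3, −78 °C to rt; AcOH, 30% H2O2, 0 °C to rt
Reagents that add atoms: hydrogen peroxide, OO
Why: Directed ortho-lithiation between two methoxy groups, borylation and peroxide oxidation of the C–B bond (1,2-aryl shift from boron to oxygen) is a standard arene hydroxylation. The two ring hydrogens of 1 are equivalent, so only the stoichiometry of the base has to be controlled.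

Step 2
Reactants: 4 2,3,5,6-tetramethoxyphenol
Product: 5 3-isopropoxy-1,2,4,5-tetramethoxybenzene
Conditions: 2-bromopropane, K2CO3, DMF, 60 °C, under N2
Reagents that add atoms: 2-bromopropane, CC(C)Br
Why: Williamson ether synthesis on the phenoxide. The isopropyl ether is inert to alkyllithium in step 3 and is cleaved in step 4 by the same Lewis acid that frees the ortho oxygen.

Step 3
Reactants: 5 3-isopropoxy-1,2,4,5-tetramethoxybenzene
Product: 8 4-isopropoxy-2,3,5,6-tetramethoxybenzaldehyde, via aryllithium 6 (not isolated), via lithium hemiaminolate 7 (not isolated)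
Conditions: n-BuLi, TMEDA, THF, 0 °C; DMF, −78 °C to rt; 1 M HCl
Reagents that add atoms: N,N-dimethylformamide, CN(C)C=O
Why: Directed ortho-metalation at the only ring C–H, which lies between two methoxy groups, followed by formylation with DMF. The tetrahedral adduct 7 collapses to the aldehyde on acidic work-up.

Step 4
Reactants: 8 4-isopropoxy-2,3,5,6-tetramethoxybenzaldehyde
Product: 9 2,4-dihydroxy-3,5,6-trimethoxybenzaldehyde
Conditions: BCl3 (3 equiv), CH2Cl2, −78 to 0 °C; H2O
Reagents that add atoms: none
Why: Lewis acid ether cleavage: BCl3 removes the methyl ether that forms a six-membered chelate with the formyl oxygen and dealkylates secondary alkyl aryl ethers, while unchelated aryl methyl ethers survive at this temperature. The two ortho methoxy groups of 8 are equivalent, and the boron chelate formed after the first cleavage should protect the second one.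

Step 5
Reactants: 9 2,4-dihydroxy-3,5,6-trimethoxybenzaldehyde
Product: 10 2,4-bis(benzyloxy)-3,5,6-trimethoxybenzaldehyde
Conditions: BnBr (2.5 equiv), K2CO3, DMF, 60 °C
Reagents that add atoms: benzyl bromide, BrCc1ccccc1
Why: Double Williamson etherification. Excess bromide and warming should also alkylate the hydrogen-bonded ortho phenol, and both new ethers are removable by hydrogenolysis at the end.

Step 6
Reactants: 10 2,4-bis(benzyloxy)-3,5,6-trimethoxybenzaldehyde
Product: 11 (E)-2,4-bis(benzyloxy)-3,5,6-trimethoxybenzaldehyde oxime
Conditions: NH2OH·HCl, NaOAc, EtOH/H2O, 70 °C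
Reagents that add atoms: hydroxylamine hydrochloride, Cl.NO
Why: Oxime condensation. The E isomer, with OH turned away from the doubly ortho-substituted ring, should be favoured, and the geometry is lost again in step 7.

Step 7
Reactants: 11 (E)-2,4-bis(benzyloxy)-3,5,6-trimethoxybenzaldehyde oxime
Product: 13 2,4-bis(benzyloxy)-3,5,6-trimethoxybenzonitrile oxide, via hydroximoyl chloride 12 (not isolated)
Conditions: NCS, DMF, rt; Et3N, CH2Cl2, 0 °C; aqueous wash, stored cold
Reagents that add atoms: none
Why: Chlorination of the aldoxime carbon followed by base-induced 1,3-elimination of HCl is the standard route to nitrile oxides. The ring has no C–H that could be chlorinated, and the two ortho alkoxy groups should make 13 isolable, as with other doubly ortho-substituted benzonitrile oxides.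

Step 8
Reactants: 13 2,4-bis(benzyloxy)-3,5,6-trimethoxybenzonitrile oxide; 14 1-(benzyloxy)-4-ethynylbenzene
Product: 15 3-[2,4-bis(benzyloxy)-3,5,6-trimethoxyphenyl]-5-[4-(benzyloxy)phenyl]isoxazole
Conditions: 14 (1.5 equiv), toluene, 80 °C
Reagents that add atoms: none
Why: The nitrile oxide is a propargyl-type 1,3-dipole that adds across the C≡C bond of 14 in a concerted, asynchronous, thermally allowed six-electron (3+2) cycloaddition, suprafacial on both partners. Its carbon (future C4) bonds to the terminal alkyne carbon (future C3) and its oxygen to the aryl-bearing carbon (future C2). The five-membered isoxazole is thus closed by the bimolecular cycloaddition itself, both ring bonds forming in one transition state, and the adduct is aromatic at once. The closest known reaction type is the Huisgen addition of isolable, doubly ortho-substituted benzonitrile oxides to terminal arylacetylenes, which gives 3,5-disubstituted isoxazoles. No stereocenter is formed. The selectivity needed is regiochemical (3,5- against 3,4-diaryl): the dominant dipole-LUMO/alkyne-HOMO interaction sets the larger alkyne coefficient, at the terminal carbon, against the dipole carbon, and the bulky dialkoxyaryl group disfavours the orientation in which it would face the aryl group of 14. The benzyloxy group at future C8a and the methoxy group at C5 block dimerisation to the furoxan, and a bath at or below 80 °C should avoid rearrangement of 13 to the isocyanate. All ether groups are spectators.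

Step 9
Reactants: 15 3-[2,4-bis(benzyloxy)-3,5,6-trimethoxyphenyl]-5-[4-(benzyloxy)phenyl]isoxazole
Product: 16 3-[2,4-bis(benzyloxy)-3,5,6-trimethoxyphenyl]-5-[4-(benzyloxy)phenyl]-4-iodoisoxazole
Conditions: NIS (1.05 equiv), TFA (cat.), MeCN, 0 °C to rt
Reagents that add atoms: N-iodosuccinimide, O=C1CCC(=O)N1I
Why: Electrophilic aromatic iodination at isoxazole C4, the enol-ether-like carbon; the cation formed there is stabilised by the ring oxygen and by the para-alkoxyphenyl group on C5. Ring A has no C–H, and attack ortho to the benzyloxy group of ring B would have only one oxygen donor, so C4 should react first with one equivalent of reagent.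

Step 10
Reactants: 16 3-[2,4-bis(benzyloxy)-3,5,6-trimethoxyphenyl]-5-[4-(benzyloxy)phenyl]-4-iodoisoxazole
Product: 17 3-[2,4-bis(benzyloxy)-3,5,6-trimethoxyphenyl]-5-[4-(benzyloxy)phenyl]-4-methoxyisoxazole
Conditions: CuI (20 mol %), 1,10-phenanthroline (40 mol %), Cs2CO3, MeOH/toluene, 110 °C, sealed tube
Reagents that add atoms: methanol, CO
Why: Ullmann-type C–O coupling of a heteroaryl iodide with an aliphatic alcohol under monovalent copper catalysis. A 3,5-disubstituted isoxazole has no C3–H and therefore resists base-induced ring opening, and benzyl and methyl ethers are inert.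

Step 11
Reactants: 17 3-[2,4-bis(benzyloxy)-3,5,6-trimethoxyphenyl]-5-[4-(benzyloxy)phenyl]-4-methoxyisoxazole
Product: 20 7-hydroxy-2-(4-hydroxyphenyl)-3,5,6,8-tetramethoxy-4H-chromen-4-one, via enaminone 18 (not isolated), via diketone 19 (not isolated)
Conditions: H2 (1–3 atm), 10% Pd/C, EtOAc/MeOH, rt; filter under N2; 2 M HCl, MeOH, 60 °C
Reagents that add atoms: water, O
Why: Catalytic hydrogenolysis should cleave the weak N–O bond and the three benzyl ethers. Aqueous acid then hydrolyses the vinylogous amide to the β-diketone, and the C8a hydroxyl adds to the C2 carbonyl with loss of water, as in the closing step of Baker–Venkataraman flavone syntheses. If ring closure precedes loss of nitrogen the same product results, and because ring A is symmetric about the C4a–C7 axis only one chromone can form.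

## Compound list

1 | 1,2,4,5-tetramethoxybenzene | COc1cc(OC)c(OC)cc1OC | starting material
2 | (2,3,5,6-tetramethoxyphenyl)lithium | [Li]c1c(OC)c(OC)cc(OC)c1OC | intermediate
3 | lithium trimethoxy(2,3,5,6-tetramethoxyphenyl)borate | [Li+].CO[B-](OC)(OC)c1c(OC)c(OC)cc(OC)c1OC | intermediate
4 | 2,3,5,6-tetramethoxyphenol | Oc1c(OC)c(OC)cc(OC)c1OC | intermediate
5 | 3-isopropoxy-1,2,4,5-tetramethoxybenzene | CC(C)Oc1c(OC)c(OC)cc(OC)c1OC | intermediate
6 | (4-isopropoxy-2,3,5,6-tetramethoxyphenyl)lithium | [Li]c1c(OC)c(OC)c(OC(C)C)c(OC)c1OC | intermediate
7 | lithium (dimethylamino)(4-isopropoxy-2,3,5,6-tetramethoxyphenyl)methanolate, racemic | [Li+].[O-]C(N(C)C)c1c(OC)c(OC)c(OC(C)C)c(OC)c1OC | intermediate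
8 | 4-isopropoxy-2,3,5,6-tetramethoxybenzaldehyde | O=Cc1c(OC)c(OC)c(OC(C)C)c(OC)c1OC | intermediate
9 | 2,4-dihydroxy-3,5,6-trimethoxybenzaldehyde | O=Cc1c(O)c(OC)c(O)c(OC)c1OC | intermediate
10 | 2,4-bis(benzyloxy)-3,5,6-trimethoxybenzaldehyde | O=Cc1c(OCc2ccccc2)c(OC)c(OCc2ccccc2)c(OC)c1OC | intermediate
11 | (E)-2,4-bis(benzyloxy)-3,5,6-trimethoxybenzaldehyde oxime | O/N=C/c1c(OCc2ccccc2)c(OC)c(OCc2ccccc2)c(OC)c1OC | intermediate
12 | (Z)-2,4-bis(benzyloxy)-N-hydroxy-3,5,6-trimethoxybenzenecarboximidoyl chloride | O/N=C(\Cl)c1c(OCc2ccccc2)c(OC)c(OCc2ccccc2)c(OC)c1OC | intermediate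
13 | 2,4-bis(benzyloxy)-3,5,6-trimethoxybenzonitrile oxide | [O-][N+]#Cc1c(OCc2ccccc2)c(OC)c(OCc2ccccc2)c(OC)c1OC | intermediate
14 | 1-(benzyloxy)-4-ethynylbenzene | C#Cc1ccc(OCc2ccccc2)cc1 | starting material
15 | 3-[2,4-bis(benzyloxy)-3,5,6-trimethoxyphenyl]-5-[4-(benzyloxy)phenyl]isoxazole | COc1c(OCc2ccccc2)c(OC)c(OCc2ccccc2)c(-c2cc(-c3ccc(OCc4ccccc4)cc3)on2)c1OC | intermediate
16 | 3-[2,4-bis(benzyloxy)-3,5,6-trimethoxyphenyl]-5-[4-(benzyloxy)phenyl]-4-iodoisoxazole | COc1c(OCc2ccccc2)c(OC)c(OCc2ccccc2)c(-c2noc(-c3ccc(OCc4ccccc4)cc3)c2I)c1OC | intermediate
17 | 3-[2,4-bis(benzyloxy)-3,5,6-trimethoxyphenyl]-5-[4-(benzyloxy)phenyl]-4-methoxyisoxazole | COc1c(OCc2ccccc2)c(OC)c(OCc2ccccc2)c(-c2noc(-c3ccc(OCc4ccccc4)cc3)c2OC)c1OC | intermediate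
18 | (2E)-3-amino-3-(2,4-dihydroxy-3,5,6-trimethoxyphenyl)-1-(4-hydroxyphenyl)-2-methoxyprop-2-en-1-one (amino group and carbonyl on the same side of the double bond) | N/C(c1c(O)c(OC)c(O)c(OC)c1OC)=C(/OC)C(=O)c1ccc(O)cc1 | intermediate
19 | 1-(2,4-dihydroxy-3,5,6-trimethoxyphenyl)-3-(4-hydroxyphenyl)-2-methoxypropane-1,3-dione, racemic and enolisable at C2 | COC(C(=O)c1ccc(O)cc1)C(=O)c1c(O)c(OC)c(O)c(OC)c1OC | intermediate
20 | 7-hydroxy-2-(4-hydroxyphenyl)-3,5,6,8-tetramethoxy-4H-chromen-4-one | COc1c(O)c(OC)c2oc(-c3ccc(O)cc3)c(OC)c(=O)c2c1OC | target

## Step count and risks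

Total step count: 11. Longest linear sequence: 11 steps (1 to 20); 14 is bought and enters at step 8.

Least certain steps:

**Step 8 (key step).** The cycloaddition of the doubly ortho-substituted dipole may be slow. Thermal rearrangement of the nitrile oxide to the isocyanate could then compete, and raising the temperature could erode regiocontrol.
Fallback, from 13 and back at 15: the alkyne is replaced by an enamine, a much more reactive dipolarophile of fixed polarity. Bought 1-[4-(benzyloxy)phenyl]ethan-1-one F1 is condensed with pyrrolidine (TiCl4, toluene) to 1-{1-[4-(benzyloxy)phenyl]ethenyl}pyrrolidine F2. 13 should add to F2 at room temperature, its carbon going to the CH2 terminus, to give the racemic 5-(pyrrolidin-1-yl)-4,5-dihydroisoxazole F3. Dilute acid eliminates pyrrolidine from F3 and gives 15.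

**Step 9.** Iodination may not stop at isoxazole C4. Competing substitution ortho to the benzyloxy group of ring B is possible, because that ring is an alkoxybenzene and the isoxazole is only moderately nucleophilic.
Fallback, from 13 and 14 and back at 17 (steps 9 and 10 are both bypassed): the C3 handle is carried into the cycloaddition as boron. 14 is deprotonated (n-BuLi, THF, −78 °C) and borylated with 2-isopropoxy-4,4,5,5-tetramethyl-1,3,2-dioxaborolane to 2-{[4-(benzyloxy)phenyl]ethynyl}-4,4,5,5-tetramethyl-1,3,2-dioxaborolane F4. Cycloaddition of 13 with F4 (toluene, 80 °C) is expected to place the boron-bearing carbon on the dipole carbon, as is usual for substituted alkynylboronates, and to give the isoxazol-4-ylboronic pinacol ester F5. Oxidation (H2O2, NaOH, THF) gives the isoxazol-4-ol F6, and O-methylation (MeI, K2CO3, acetone) gives 17.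

**Step 10.** Reductive loss of iodine may outrun C–O bond formation, because the iodide is flanked by two aryl groups, one of them twisted and doubly ortho-substituted, which slows the copper-mediated substitution.
Fallback, from 16 and back at 17: iodine–magnesium exchange with i-PrMgCl·LiCl (THF, −20 °C) gives the isoxazol-4-ylmagnesium chloride F7. Trapping with B(OMe)3 gives the dimethyl isoxazol-4-ylboronate F8, and oxidation (H2O2, NaOH) gives the isoxazol-4-ol F6, which is methylated (MeI, K2CO3) to 17.

**Step 4.** The temperature needed to remove the isopropyl group may also start cleavage of a second methyl ether (the other ortho methoxy group or one next to the newly freed C4 oxygen). If the mixture is kept cold, dealkylation may remain incomplete.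
Fallback, from 4 and back at 9: the C7 oxygen is protected as an acetal, which a Lewis acid removes already at −78 °C. 4 is alkylated with chloromethyl methyl ether (i-Pr2NEt, CH2Cl2) to 1,2,4,5-tetramethoxy-3-(methoxymethoxy)benzene F9. Lithiation and formylation as in step 3 (n-BuLi, TMEDA; DMF; neutral work-up) give 2,3,5,6-tetramethoxy-4-(methoxymethoxy)benzaldehyde F10. BCl3 at −78 °C then removes the acetal and the chelated ortho methyl group and gives 9.

**Step 11.** Hydrogenolysis of the N–O bond in the tetrasubstituted, hindered isoxazole may lag behind debenzylation, and over-reduction or air oxidation of the electron-rich polyphenol could set in during the long exposure.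
Fallback, from 17 and back at 18: the N–O bond is cleaved first with Mo(CO)6 (MeCN/H2O, 80 °C), which leaves benzyl ethers alone and gives (2E)-3-amino-3-[2,4-bis(benzyloxy)-3,5,6-trimethoxyphenyl]-1-[4-(benzyloxy)phenyl]-2-methoxyprop-2-en-1-one F11. A short hydrogenolysis (H2, Pd/C) of F11 then gives 18, which is treated with acid as in step 11.

## Further compounds

F1 | step 8 | 1-[4-(benzyloxy)phenyl]ethan-1-one | CC(=O)c1ccc(OCc2ccccc2)cc1
F2 | step 8 | 1-{1-[4-(benzyloxy)phenyl]ethenyl}pyrrolidine | C=C(N1CCCC1)c1ccc(OCc2ccccc2)cc1
F3 | step 8 | 3-[2,4-bis(benzyloxy)-3,5,6-trimethoxyphenyl]-5-[4-(benzyloxy)phenyl]-5-(pyrrolidin-1-yl)-4,5-dihydroisoxazole, racemic | COc1c(OCc2ccccc2)c(OC)c(OCc2ccccc2)c(C2=NOC(N3CCCC3)(c3ccc(OCc4ccccc4)cc3)C2)c1OC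
F4 | step 9 | 2-{[4-(benzyloxy)phenyl]ethynyl}-4,4,5,5-tetramethyl-1,3,2-dioxaborolane | CC1(C)OB(C#Cc2ccc(OCc3ccccc3)cc2)OC1(C)C
F5 | step 9 | 3-[2,4-bis(benzyloxy)-3,5,6-trimethoxyphenyl]-5-[4-(benzyloxy)phenyl]-4-(4,4,5,5-tetramethyl-1,3,2-dioxaborolan-2-yl)isoxazole | COc1c(OCc2ccccc2)c(OC)c(OCc2ccccc2)c(-c2noc(-c3ccc(OCc4ccccc4)cc3)c2B2OC(C)(C)C(C)(C)O2)c1OC
F6 | step 9 | 3-[2,4-bis(benzyloxy)-3,5,6-trimethoxyphenyl]-5-[4-(benzyloxy)phenyl]isoxazol-4-ol | COc1c(OCc2ccccc2)c(OC)c(OCc2ccccc2)c(-c2noc(-c3ccc(OCc4ccccc4)cc3)c2O)c1OC
F7 | step 10 | {3-[2,4-bis(benzyloxy)-3,5,6-trimethoxyphenyl]-5-[4-(benzyloxy)phenyl]isoxazol-4-yl}magnesium chloride | COc1c(OCc2ccccc2)c(OC)c(OCc2ccccc2)c(-c2noc(-c3ccc(OCc4ccccc4)cc3)c2[Mg]Cl)c1OC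
F8 | step 10 | dimethyl {3-[2,4-bis(benzyloxy)-3,5,6-trimethoxyphenyl]-5-[4-(benzyloxy)phenyl]isoxazol-4-yl}boronate | COc1c(OCc2ccccc2)c(OC)c(OCc2ccccc2)c(-c2noc(-c3ccc(OCc4ccccc4)cc3)c2B(OC)OC)c1OC
F9 | step 4 | 1,2,4,5-tetramethoxy-3-(methoxymethoxy)benzene | COCOc1c(OC)c(OC)cc(OC)c1OC
F10 | step 4 | 2,3,5,6-tetramethoxy-4-(methoxymethoxy)benzaldehyde | COCOc1c(OC)c(OC)c(C=O)c(OC)c1OC
F11 | step 11 | (2E)-3-amino-3-[2,4-bis(benzyloxy)-3,5,6-trimethoxyphenyl]-1-[4-(benzyloxy)phenyl]-2-methoxyprop-2-en-1-one | N/C(c1c(OCc2ccccc2)c(OC)c(OCc2ccccc2)c(OC)c1OC)=C(/OC)C(=O)c1ccc(OCc2ccccc2)cc1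
A1 | alternative 1 | 2-[4-(benzyloxy)phenyl]-7-tert-butoxy-5,8-dihydroxy-3,6-dimethoxy-4H-chromen-4-one | COc1c(OC(C)(C)C)c(O)c2oc(-c3ccc(OCc4ccccc4)cc3)c(OC)c(=O)c2c1O
A2 | alternative 1 | 4-{6-[4-(benzyloxy)phenyl]-5-methoxy-4-oxo-4H-pyran-3-yl}-2-tert-butoxy-4-hydroxy-3-methoxycyclobut-2-en-1-one, racemic | COC1=C(OC(C)(C)C)C(=O)C1(O)c1coc(-c2ccc(OCc3ccccc3)cc2)c(OC)c1=O
A3 | alternative 1 | 3-tert-butoxy-4-methoxycyclobut-3-ene-1,2-dione | COC1=C(OC(C)(C)C)C(=O)C1=O
A4 | alternative 1 | 2-[4-(benzyloxy)phenyl]-5-bromo-3-methoxy-4H-pyran-4-one | COc1c(-c2ccc(OCc3ccccc3)cc2)occ(Br)c1=O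
A5 | alternative 2 | 7-(benzyloxy)-2-[4-(benzyloxy)phenyl]-5,6-dimethoxy-4H-chromen-4-one | COc1c(OCc2ccccc2)cc2oc(-c3ccc(OCc4ccccc4)cc3)cc(=O)c2c1OC
A6 | alternative 2 | 4-(benzyloxy)-2,3-dimethoxy-6-(trimethylsilyl)phenyl trifluoromethanesulfonate | COc1c(OC)c(OCc2ccccc2)cc([Si](C)(C)C)c1OS(=O)(=O)C(F)(F)F
A7 | alternative 2 | 3-[4-(benzyloxy)phenyl]propiolic acid | OC(=O)C#Cc1ccc(OCc2ccccc2)cc1
A8 | alternative 3 | 7-(benzyloxy)-2-(4-hydroxyphenyl)-3,5,6,8-tetramethoxy-4H-chromen-4-one | COc1c(OCc2ccccc2)c(OC)c2oc(-c3ccc(O)cc3)c(OC)c(=O)c2c1OC
A9 | alternative 3 | 7-(benzyloxy)-2-ethynyl-3,5,6,8-tetramethoxy-4H-chromen-4-one | COc1c(OCc2ccccc2)c(OC)c2oc(C#C)c(OC)c(=O)c2c1OC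
A10 | alternative 3 | (E)-1-methoxy-3-(trimethylsilyloxy)buta-1,3-diene | CO/C=C/C(=C)O[Si](C)(C)C
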